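## Structural features

The target is a resveratrol dehydrodimer built on a 2,3-dihydro-1-benzofuran: benzo ring A is fused to dihydrofuran ring B, C2 carries a 4-hydroxyphenyl group (ring C), C3 a 3,5-dihydroxyphenyl group (ring D), and C5, para to O1, an (E)-2-(3,5-dihydroxyphenyl)ethenyl arm (ring E). C2 and C3 are adjacent stereocentres; with the priorities O1 > ring C > C3 at C2 and C2 > C3a > ring D at C3, (2S,3S) is the isomer with rings C and D trans, and the SMILES string encodes the same arrangement, so no structure needs correction. C2 is a benzylic ether carbon whose aryl ring has a free para hydroxyl, so O1–C2 can open to a p-quinone methide under acid or base; this makes trans the thermodynamic arrangement and C2 self-correcting, but it also makes ring B fragile. The other fragile features are the five free phenols, which are easily oxidised, and the stilbene, which isomerises in light, adds electrophiles in acid and rules out hydrogenolysis. The real difficulty is therefore the absolute configuration at C3, a methine flanked by two aryl rings and C2 with no heteroatom or carbonyl group to hold on to, and reaching it without a long protecting-group sequence. Read backwards, C2 and C3 are the two carbons of an (E)-stilbene whose C2 end is benzylic to ring C and whose C3 end carries ring A with a hydroxyl group ortho to the alkene. The key step exploits exactly this: arylpalladation that brings ring D to C3 leaves palladium on C2, where the para hydroxyl of ring C can expel it as a p-quinone methide, and the ring A oxygen then forms O1–C2.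

## Logic of the disconnections

**11 to 10.** The four O–CH2Ph bonds on rings D and E are cut. The resorcinol hydroxyls must be masked through the oxidative palladium step and the basic olefination, and benzyl is chosen because 5 and 8 are bought with it and one non-reductive operation removes all four. The ring C hydroxyl is never protected, because it is the working group of the key step, so the route has no protection step at all. The demand on the forward step is a cleavage that spares the alkene and ionises neither O1–C2 nor the stilbene; this is met by BCl3 at low temperature with a cation scavenger.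

**10 to 7 and 9.** The C=C bond of the arm is cut. An E-selective olefination makes it reliably, and making it late keeps a second para-oxygenated stilbene, which could itself insert or ionise, out of the key step. Ring E and two carbons are removed and only a formyl group is left on ring A. The forward step has to run with strong base on the free phenol of 7, so one extra equivalent of base and a low temperature are needed.

**9 to 8.** The P–C bond is cut; a Michaelis–Arbuzov reaction on a bought benzylic bromide makes it and asks for nothing special.

**7 to 4 and 5, through 6.** The bonds C3–ring D and O1–C2 are cut, which are the two bonds an oxyarylation of an alkene forms. Ring B and both stereocentres disappear together, leaving an achiral, planar stilbene and a bought boronic acid. The forward step must put palladium on C2 and not on C3, select one alkene face, ionise to 6 faster than β-hydride elimination, and tolerate two free phenols and an aldehyde under divalent palladium, divalent copper and O2. The formyl group has three jobs: it is the handle for the arm, it makes ring A the poorer partner for palladium, and it makes the ring A phenol less nucleophilic and less oxidisable.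

**4 to 1 and 2, through 3.** The bond between ring A and the alkene carbon (the later C3a–C3 bond) is cut. A Heck reaction gives the (E)-alkene directly, and 2 is the stable, storable form of 4-vinylphenol. Both pieces are commercial. The forward step needs oxidative addition into a bromide ortho to a free hydroxyl, and the acetate is removed in the same flask, so 4 costs one step.

## Other disconnections considered

**Alternative 1:** The cut removes both aryl–carbon bonds of ring B, C2–ring C and C3–ring D, and leads back to methyl 1-benzofuran-5-carboxylate A1, 1-(benzyloxy)-4-iodobenzene A2 and 5. In the forward step the arylpalladium iodide from A2 would add syn across C2=C3 of A1 with the aryl group on C2, and the benzylic C3–palladium bond would be coupled with 5 to give the cis ester A3 (2R,3S).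
- In its favour: two C–C bonds and both stereocentres come from three bought compounds in one operation, which is more skeletal construction per step than the chosen plan offers. After syn addition H2 is anti to palladium, so β-hydride elimination is excluded by geometry, whereas the chosen plan has to outrun it. No free phenol meets the catalyst. On these three points the alternative is the better.
- Against it: the C2=C3 bond belongs to an aromatic ring and should insert reluctantly, so direct biaryl coupling of A2 with 5 is the expected competitor. An intermolecular enantioselective version is no better supported by precedent than the chosen step (equal). A3 is cis, so C2 must afterwards be epimerised by acid through the ring-opened benzylic cation, and the ester must be reduced and reoxidised before the olefination.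
- Step economy: about seven steps with six in the longest line, against five and four. The fifth benzyl ether falls in the same last step and costs nothing (equal).

**Alternative 2:** The cut is C2–C3, and ring B is closed from the acyclic ether 1-{[4-(benzyloxy)phenyl]methoxy}-2-{[3,5-bis(benzyloxy)phenyl](diazo)methyl}-4-bromobenzene A4. With Rh2(R-PTAD)4 or its enantiomer the donor/donor carbene would insert into the benzylic ether C–H bond and give the cis bromide A5 (2R,3S).
- In its favour: this insertion is an established reaction type for exactly this class of 2,3-diaryl-2,3-dihydrobenzofurans, so on precedent it is clearly the better plan. The bond is formed intramolecularly, so no regiochemical question arises (better). The bromide carries the arm as well as the formyl group does (equal).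
- Against it: A4 needs an ether formation, a diaryl ketone, its hydrazone and an oxidation to an unstabilised diazo compound, so several operations precede the ring closure where the chosen plan needs one. All phenols must be protected. The product is cis and C2 must be inverted afterwards.
- Mechanistically both plans set two stereocentres in the ring-forming step. Here the catalyst sets both and C2 is then corrected; in the chosen plan the catalyst sets C3 and thermodynamics sets C2 directly.
- Step economy: about ten steps against five. This is why it serves as the fallback and not as the first choice.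

**Alternative 3:** Only O1–C2 is cut; the substrate is the enantioenriched triarylethane methyl 3-{(1S)-1-[3,5-bis(benzyloxy)phenyl]-2-(4-hydroxyphenyl)ethyl}-4-hydroxybenzoate A6. Anodic oxidation at constant current would take two electrons and two protons from its 4-hydroxybenzyl unit, and the ring A phenol would capture the resulting p-quinone methide to give the trans ester A7 (2S,3S).
- In its favour: the ring closure is the same 5-exo-trig 1,6-addition as in the chosen plan, with the same thermodynamic trans control (equal). No metal, no ligand and no regiochemical question at an alkene are involved (better). The ester-bearing ring A phenol should be much harder to oxidise than the ring C phenol, so the anode should pick the right ring.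
- Against it: the step forms no C–C bond and sets only C2. C3 has to be set earlier in A6 by a separate asymmetric step, for example asymmetric hydrogenation of the corresponding alkene, so the hard problem is moved and not solved. A7 keeps a 4-hydroxybenzyl ether about as oxidisable as A6, so over-oxidation to the benzofuran is to be feared. Tautomerisation of the quinone methide at C3 is the same risk as in the chosen plan (equal).
- Step economy: A6 alone should need about as many steps as the whole chosen route, and the ester adds two redox steps.

Key step: step 2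

Assumption: the facial sense of the pyridine-oxazoline ligand on this 1,2-diarylethene cannot be taken from a close analogy; the (S)-tert-butyl ligand is written, and its (R)-enantiomer, equally accessible, is to be used if the (S)-ligand proves to lead to the (3R) series.

## Route

Step 1
Reactants: 1 3-bromo-4-hydroxybenzaldehyde; 2 4-ethenylphenyl acetate (4-acetoxystyrene)
Product: 4 4-hydroxy-3-[(E)-2-(4-hydroxyphenyl)ethenyl]benzaldehyde, via stilbene acetate 3 (not isolated)
Conditions: Pd(OAc)2 (3 mol%), P(o-tol)3 (6 mol%), Et3N, DMF, 100 °C; then MeOH, K2CO3, 23 °C; aq. citric acid; recrystallise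
Reagents that add atoms: none
Why: Mizoroki–Heck reaction: oxidative addition of the aryl bromide to zerovalent palladium, syn insertion of the terminal alkene at its CH2 carbon and syn β-hydride elimination should give the (E)-stilbene 3. Any acetyl migration between the two phenols is harmless, because base-catalysed transesterification with methanol (K2CO3 as base catalyst) then frees both phenols in the same flask. 4 is purified carefully so that no achiral palladium or phosphine reaches step 2.

Step 2
Reactants: 4 4-hydroxy-3-[(E)-2-(4-hydroxyphenyl)ethenyl]benzaldehyde; 5 [3,5-bis(benzyloxy)phenyl]boronic acid (2.5 equiv)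
Product: 7 (2S,3S)-3-[3,5-bis(benzyloxy)phenyl]-2-(4-hydroxyphenyl)-2,3-dihydro-1-benzofuran-5-carbaldehyde (trans), via p-quinone methide 6 (not isolated)
Conditions: Pd(CH3CN)2(OTs)2 (8 mol%), (S)-4-tert-butyl-2-[5-(trifluoromethyl)pyridin-2-yl]-4,5-dihydro-1,3-oxazole (12 mol%), Cu(OTf)2 (5 mol%), O2 (1 atm), 3 Å molecular sieves, DMF, 23 °C
Reagents that add atoms: none
Why: Proposed new method: transmetalation of 5 to the cationic divalent palladium–pyridine-oxazoline complex is followed by syn insertion of the (E)-alkene of 4 with ring D on C3 and palladium on C2; the benzylic C2–Pd bond then ionises with loss of the ring C phenol proton and of zerovalent palladium to p-quinone methide 6, the ring A phenol adds to C2, and O2 with Cu(OTf)2 returns palladium to the divalent state. The closest known reaction types are the enantioselective palladium-catalysed difunctionalisations of vinylphenols that pass through quinone methides and the pyridine-oxazoline-controlled oxidative Heck arylation with arylboronic acids; new is their union on a 1,2-diarylethene, with a para phenol as the relay and a second phenol as the internal nucleophile. Ring B closes by a 5-exo-trig 1,6-addition of O1 to the methide carbon of 6. C3 is set in the insertion, where the tert-butyl group of the ligand decides which alkene face receives ring D; C2 is planar in 6 and is set in the ring closure, which places rings C and D trans both kinetically and, because the addition is reversible under the mildly acidic conditions, thermodynamically. The step needs palladium on C2 and not on C3: ring C is unhindered, coplanar with the alkene and electron-rich, and so offers the better η3-benzyl contact to cationic palladium, whereas ring A is ortho-substituted and made a poorer π-donor by the formyl group. It also needs ionisation to 6 faster than β-hydride elimination of H3, for which the free para hydroxyl of ring C is the driving group, and ring closure faster than tautomerisation of 6, for which the ortho position of the ring A hydroxyl provides a five-membered transition state. The formyl group further lowers the nucleophilicity and oxidisability of the ring A phenol, which should hold back Wacker-type cyclisation to a 2-arylbenzofuran and phenol coupling, and 5 is used in excess because part of it is lost to homocoupling and oxidation.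

Step 3
Reactants: 8 1,3-bis(benzyloxy)-5-(bromomethyl)benzene (3,5-bis(benzyloxy)benzyl bromide)
Product: 9 diethyl {[3,5-bis(benzyloxy)phenyl]methyl}phosphonate
Conditions: P(OEt)3 (neat), 130 °C
Reagents that add atoms: triethyl phosphite, CCOP(OCC)OCC
Why: Michaelis–Arbuzov reaction: SN2 attack of phosphorus on the benzylic bromide and dealkylation of the phosphonium salt by bromide; the aryl benzyl ethers are inert.

Step 4
Reactants: 7 (2S,3S)-3-[3,5-bis(benzyloxy)phenyl]-2-(4-hydroxyphenyl)-2,3-dihydro-1-benzofuran-5-carbaldehyde; 9 diethyl {[3,5-bis(benzyloxy)phenyl]methyl}phosphonate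
Product: 10 4-[(2S,3S)-3-[3,5-bis(benzyloxy)phenyl]-5-{(E)-2-[3,5-bis(benzyloxy)phenyl]ethenyl}-2,3-dihydro-1-benzofuran-2-yl]phenol
Conditions: KOtBu (2.5 equiv), THF, 0 °C to 23 °C
Reagents that add atoms: none
Why: Horner–Wadsworth–Emmons reaction: the first equivalent of KOtBu turns the ring C phenol into a phenoxide that is not conjugated to the formyl group, so the carbonyl stays electrophilic; the potassium salt of 9 adds and the oxaphosphetane collapses to the (E)-alkene, the usual outcome for benzylic phosphonates and aromatic aldehydes. C2 and C3 carry no hydrogen acidic enough for tert-butoxide, and the low temperature should keep the phenoxide from opening ring B.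

Step 5
Reactants: 10 4-[(2S,3S)-3-[3,5-bis(benzyloxy)phenyl]-5-{(E)-2-[3,5-bis(benzyloxy)phenyl]ethenyl}-2,3-dihydro-1-benzofuran-2-yl]phenol
Product: 11 (2S,3S)-trans-δ-viniferin
Conditions: BCl3 (10 equiv), C6HMe5 (12 equiv), CH2Cl2, −78 °C; then CHCl3–MeOH, −78 °C to 23 °C; water
Reagents that add atoms: none
Why: Lewis-acid cleavage of aryl benzyl ethers: BCl3 binds the ether oxygens and the benzyl cations pass to pentamethylbenzene by Friedel–Crafts alkylation, a non-basic scavenger that keeps them off rings D and E and off the alkene; at −78 °C neither the stilbene nor O1–C2 should ionise, and methanol frees the phenols from their borates. Should O1–C2 open reversibly, reclosure returns the trans isomer and C3 is not involved.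

## Compound list

1 | 3-bromo-4-hydroxybenzaldehyde | O=Cc1ccc(O)c(Br)c1 | starting material
2 | 4-ethenylphenyl acetate (4-acetoxystyrene) | CC(=O)Oc1ccc(C=C)cc1 | starting material
3 | 4-[(E)-2-(5-formyl-2-hydroxyphenyl)ethenyl]phenyl acetate | CC(=O)Oc1ccc(/C=C/c2cc(C=O)ccc2O)cc1 | intermediate
4 | 4-hydroxy-3-[(E)-2-(4-hydroxyphenyl)ethenyl]benzaldehyde | O=Cc1ccc(O)c(/C=C/c2ccc(O)cc2)c1 | intermediate
5 | [3,5-bis(benzyloxy)phenyl]boronic acid | OB(O)c1cc(OCc2ccccc2)cc(OCc2ccccc2)c1 | starting material
6 | 3-[(1S)-1-[3,5-bis(benzyloxy)phenyl]-2-(4-oxocyclohexa-2,5-dien-1-ylidene)ethyl]-4-hydroxybenzaldehyde (p-quinone methide) | O=C1C=CC(=C[C@H](c2cc(C=O)ccc2O)c2cc(OCc3ccccc3)cc(OCc3ccccc3)c2)C=C1 | intermediate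
7 | (2S,3S)-3-[3,5-bis(benzyloxy)phenyl]-2-(4-hydroxyphenyl)-2,3-dihydro-1-benzofuran-5-carbaldehyde (trans) | Oc1ccc([C@H]2Oc3ccc(C=O)cc3[C@@H]2c2cc(OCc4ccccc4)cc(OCc4ccccc4)c2)cc1 | intermediate
8 | 1,3-bis(benzyloxy)-5-(bromomethyl)benzene | BrCc1cc(OCc2ccccc2)cc(OCc2ccccc2)c1 | starting material
9 | diethyl {[3,5-bis(benzyloxy)phenyl]methyl}phosphonate | CCOP(=O)(Cc1cc(OCc2ccccc2)cc(OCc2ccccc2)c1)OCC | intermediate
10 | 4-[(2S,3S)-3-[3,5-bis(benzyloxy)phenyl]-5-{(E)-2-[3,5-bis(benzyloxy)phenyl]ethenyl}-2,3-dihydro-1-benzofuran-2-yl]phenol (trans) | Oc1ccc([C@H]2Oc3ccc(/C=C/c4cc(OCc5ccccc5)cc(OCc5ccccc5)c4)cc3[C@@H]2c2cc(OCc4ccccc4)cc(OCc4ccccc4)c2)cc1 | intermediate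
11 | 5-[(2S,3S)-5-[(E)-2-(3,5-dihydroxyphenyl)ethenyl]-2-(4-hydroxyphenyl)-2,3-dihydro-1-benzofuran-3-yl]benzene-1,3-diol, (2S,3S)-trans-δ-viniferin | Oc1ccc([C@H]2Oc3ccc(/C=C/c4cc(O)cc(O)c4)cc3[C@@H]2c2cc(O)cc(O)c2)cc1 | target

## Step count and least certain steps

Total step count: 5. Longest linear sequence: 4 steps (steps 1, 2, 4 and 5, from 1 to 11); step 3 is the side branch.

**Step 2 (key step).** Four processes are most likely to go wrong.
- Insertion in the opposite regiochemical sense, with the aryl group on C2 and palladium on C3. In a cationic insertion the migrating aryl group tends to go to the alkene carbon next to the better donor ring, and this electronic preference works against the benzyl-stabilisation and steric arguments used above.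
- β-Hydride elimination of H3 outrunning ionisation of the C2–Pd bond. It needs only rotation about C2–C3 and would give a triarylethene without a stereocentre.
- Copper-promoted O-arylation of the acidic ring A phenol by 5 (Chan–Lam coupling) and oxidative coupling of the 4-hydroxystilbene.
- Poor facial selectivity, because both alkene substituents are flat aryl groups.

Levers inside the step are a substoichiometric weak base that ionises only the more acidic ring A phenol so that its oxygen pushes electron density towards C2, reoxidation without copper, and a lower temperature.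

The fallback uses known reaction types and replaces the alkene difunctionalisation by a donor/donor carbene C–H insertion. It sets out from 5 and comes back to the route at 11. 5-Bromo-2-hydroxybenzaldehyde is O-alkylated with 4-(benzyloxy)benzyl chloride (K2CO3, DMF) to 2-{[4-(benzyloxy)phenyl]methoxy}-5-bromobenzaldehyde F1. Rhodium-catalysed 1,2-addition of 5 (Rh(acac)(CO)2, P(t-Bu)3, aqueous DME) gives the racemic carbinol (2-{[4-(benzyloxy)phenyl]methoxy}-5-bromophenyl)[3,5-bis(benzyloxy)phenyl]methanol F2. MnO2 oxidises it to (2-{[4-(benzyloxy)phenyl]methoxy}-5-bromophenyl)[3,5-bis(benzyloxy)phenyl]methanone F3, and hydrazine hydrate in hot ethanol with a little acetic acid gives the hydrazone [(2-{[4-(benzyloxy)phenyl]methoxy}-5-bromophenyl)[3,5-bis(benzyloxy)phenyl]methylidene]hydrazine F4. Oxidation of F4 with MnO2 gives the diazo compound A4, which is added cold to the enantiomer of Rh2(PTAD)4 that leads to the (3S) series and should give the cis-dihydrobenzofuran A5. CF3CO2H in CH2Cl2 opens O1–C2 reversibly to the 4-benzyloxybenzyl cation and epimerises C2 to (2S,3S)-2-[4-(benzyloxy)phenyl]-3-[3,5-bis(benzyloxy)phenyl]-5-bromo-2,3-dihydro-1-benzofuran F5. Bromine–lithium exchange (n-BuLi, THF, −78 °C) and DMF give (2S,3S)-2-[4-(benzyloxy)phenyl]-3-[3,5-bis(benzyloxy)phenyl]-2,3-dihydro-1-benzofuran-5-carbaldehyde F6. Olefination with 9 as in step 4 (one equivalent of base suffices) gives (2S,3S)-2-[4-(benzyloxy)phenyl]-3-[3,5-bis(benzyloxy)phenyl]-5-{(E)-2-[3,5-bis(benzyloxy)phenyl]ethenyl}-2,3-dihydro-1-benzofuran F7, and the conditions of step 5 remove all five benzyl groups to give 11.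

**Step 4.** The most likely failure is phenoxide-triggered opening of ring B (a retro-oxa-Michael reaction made easier by the para-formyl aryloxide as leaving group), followed by tautomerisation of the quinone methide to a triarylethene. This would destroy both stereocentres irreversibly, whereas simple reclosure is harmless. A second concern is slow olefination if the potassium phenoxide is poorly soluble.

The fallback removes the phenoxide instead of tuning the base. It sets out from 7 and comes back at 10. Silylation (i-Pr3SiCl, imidazole, DMF) gives (2S,3S)-3-[3,5-bis(benzyloxy)phenyl]-2-{4-[(triisopropylsilyl)oxy]phenyl}-2,3-dihydro-1-benzofuran-5-carbaldehyde F8. Olefination with 9 (NaH, THF) gives {4-[(2S,3S)-3-[3,5-bis(benzyloxy)phenyl]-5-{(E)-2-[3,5-bis(benzyloxy)phenyl]ethenyl}-2,3-dihydro-1-benzofuran-2-yl]phenoxy}tri(propan-2-yl)silane F9. Bu4NF buffered with acetic acid (THF, 0 °C) then returns 10.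

**Step 5.** The most likely failure is ionisation of O1–C2 or protonation of the stilbene by the Lewis acid or by HCl, followed by Friedel–Crafts capture by the electron-rich resorcinol rings (skeletal rearrangement to indane-type dimers) or by the scavenger. Incomplete cleavage of the last benzyl ether is the second concern.

The fallback changes the protecting group to one removed by fluoride. It sets out from 4 and comes back at 11.
- {3,5-Bis[(tert-butyldimethylsilyl)oxy]phenyl}boronic acid F10, made from the corresponding aryl bromide by bromine–lithium exchange and borylation, replaces 5 under the conditions of step 2. This should give (2S,3S)-3-{3,5-bis[(tert-butyldimethylsilyl)oxy]phenyl}-2-(4-hydroxyphenyl)-2,3-dihydro-1-benzofuran-5-carbaldehyde F11.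
- Olefination with diethyl ({3,5-bis[(tert-butyldimethylsilyl)oxy]phenyl}methyl)phosphonate F12 (made as in step 3 from the silylated benzylic bromide; NaH, THF) gives 4-[(2S,3S)-3-{3,5-bis[(tert-butyldimethylsilyl)oxy]phenyl}-5-[(E)-2-{3,5-bis[(tert-butyldimethylsilyl)oxy]phenyl}ethenyl]-2,3-dihydro-1-benzofuran-2-yl]phenol F13. Partial loss of silyl groups at this stage does not matter.
- Et3N·3HF in THF then removes all four silyl groups without Lewis acid and gives 11.

## Further compounds

F1 | step 2 | 2-{[4-(benzyloxy)phenyl]methoxy}-5-bromobenzaldehyde | O=Cc1cc(Br)ccc1OCc1ccc(OCc2ccccc2)cc1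
F2 | step 2 | (2-{[4-(benzyloxy)phenyl]methoxy}-5-bromophenyl)[3,5-bis(benzyloxy)phenyl]methanol (racemic) | OC(c1cc(Br)ccc1OCc1ccc(OCc2ccccc2)cc1)c1cc(OCc2ccccc2)cc(OCc2ccccc2)c1
F3 | step 2 | (2-{[4-(benzyloxy)phenyl]methoxy}-5-bromophenyl)[3,5-bis(benzyloxy)phenyl]methanone | O=C(c1cc(Br)ccc1OCc1ccc(OCc2ccccc2)cc1)c1cc(OCc2ccccc2)cc(OCc2ccccc2)c1
F4 | step 2 | [(2-{[4-(benzyloxy)phenyl]methoxy}-5-bromophenyl)[3,5-bis(benzyloxy)phenyl]methylidene]hydrazine | NN=C(c1cc(Br)ccc1OCc1ccc(OCc2ccccc2)cc1)c1cc(OCc2ccccc2)cc(OCc2ccccc2)c1
F5 | step 2 | (2S,3S)-2-[4-(benzyloxy)phenyl]-3-[3,5-bis(benzyloxy)phenyl]-5-bromo-2,3-dihydro-1-benzofuran (trans) | c1ccccc1COc1ccc([C@H]2Oc3ccc(Br)cc3[C@@H]2c2cc(OCc4ccccc4)cc(OCc4ccccc4)c2)cc1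
F6 | step 2 | (2S,3S)-2-[4-(benzyloxy)phenyl]-3-[3,5-bis(benzyloxy)phenyl]-2,3-dihydro-1-benzofuran-5-carbaldehyde (trans) | c1ccccc1COc1ccc([C@H]2Oc3ccc(C=O)cc3[C@@H]2c2cc(OCc4ccccc4)cc(OCc4ccccc4)c2)cc1
F7 | step 2 | (2S,3S)-2-[4-(benzyloxy)phenyl]-3-[3,5-bis(benzyloxy)phenyl]-5-{(E)-2-[3,5-bis(benzyloxy)phenyl]ethenyl}-2,3-dihydro-1-benzofuran (trans) | c1ccccc1COc1ccc([C@H]2Oc3ccc(/C=C/c4cc(OCc5ccccc5)cc(OCc5ccccc5)c4)cc3[C@@H]2c2cc(OCc4ccccc4)cc(OCc4ccccc4)c2)cc1
F8 | step 4 | (2S,3S)-3-[3,5-bis(benzyloxy)phenyl]-2-{4-[(triisopropylsilyl)oxy]phenyl}-2,3-dihydro-1-benzofuran-5-carbaldehyde (trans) | CC(C)[Si](C(C)C)(C(C)C)Oc1ccc([C@H]2Oc3ccc(C=O)cc3[C@@H]2c2cc(OCc4ccccc4)cc(OCc4ccccc4)c2)cc1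
F9 | step 4 | {4-[(2S,3S)-3-[3,5-bis(benzyloxy)phenyl]-5-{(E)-2-[3,5-bis(benzyloxy)phenyl]ethenyl}-2,3-dihydro-1-benzofuran-2-yl]phenoxy}tri(propan-2-yl)silane (trans) | CC(C)[Si](C(C)C)(C(C)C)Oc1ccc([C@H]2Oc3ccc(/C=C/c4cc(OCc5ccccc5)cc(OCc5ccccc5)c4)cc3[C@@H]2c2cc(OCc4ccccc4)cc(OCc4ccccc4)c2)cc1
F10 | step 5 | {3,5-bis[(tert-butyldimethylsilyl)oxy]phenyl}boronic acid | OB(O)c1cc(O[Si](C)(C)C(C)(C)C)cc(O[Si](C)(C)C(C)(C)C)c1
F11 | step 5 | (2S,3S)-3-{3,5-bis[(tert-butyldimethylsilyl)oxy]phenyl}-2-(4-hydroxyphenyl)-2,3-dihydro-1-benzofuran-5-carbaldehyde (trans) | Oc1ccc([C@H]2Oc3ccc(C=O)cc3[C@@H]2c2cc(O[Si](C)(C)C(C)(C)C)cc(O[Si](C)(C)C(C)(C)C)c2)cc1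
F12 | step 5 | diethyl ({3,5-bis[(tert-butyldimethylsilyl)oxy]phenyl}methyl)phosphonate | CCOP(=O)(Cc1cc(O[Si](C)(C)C(C)(C)C)cc(O[Si](C)(C)C(C)(C)C)c1)OCC
F13 | step 5 | 4-[(2S,3S)-3-{3,5-bis[(tert-butyldimethylsilyl)oxy]phenyl}-5-[(E)-2-{3,5-bis[(tert-butyldimethylsilyl)oxy]phenyl}ethenyl]-2,3-dihydro-1-benzofuran-2-yl]phenol (trans) | Oc1ccc([C@H]2Oc3ccc(/C=C/c4cc(O[Si](C)(C)C(C)(C)C)cc(O[Si](C)(C)C(C)(C)C)c4)cc3[C@@H]2c2cc(O[Si](C)(C)C(C)(C)C)cc(O[Si](C)(C)C(C)(C)C)c2)cc1
A1 | alternative 1 | methyl 1-benzofuran-5-carboxylate | COC(=O)c1ccc2occc2c1
A2 | alternative 1 | 1-(benzyloxy)-4-iodobenzene | Ic1ccc(OCc2ccccc2)cc1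
A3 | alternative 1 | methyl (2R,3S)-2-[4-(benzyloxy)phenyl]-3-[3,5-bis(benzyloxy)phenyl]-2,3-dihydro-1-benzofuran-5-carboxylate (cis) | c1ccccc1COc1ccc([C@@H]2Oc3ccc(C(=O)OC)cc3[C@@H]2c2cc(OCc4ccccc4)cc(OCc4ccccc4)c2)cc1
A4 | alternative 2 | 1-{[4-(benzyloxy)phenyl]methoxy}-2-{[3,5-bis(benzyloxy)phenyl](diazo)methyl}-4-bromobenzene | [N-]=[N+]=C(c1cc(Br)ccc1OCc1ccc(OCc2ccccc2)cc1)c1cc(OCc2ccccc2)cc(OCc2ccccc2)c1
A5 | alternative 2 | (2R,3S)-2-[4-(benzyloxy)phenyl]-3-[3,5-bis(benzyloxy)phenyl]-5-bromo-2,3-dihydro-1-benzofuran (cis) | c1ccccc1COc1ccc([C@@H]2Oc3ccc(Br)cc3[C@@H]2c2cc(OCc4ccccc4)cc(OCc4ccccc4)c2)cc1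
A6 | alternative 3 | methyl 3-{(1S)-1-[3,5-bis(benzyloxy)phenyl]-2-(4-hydroxyphenyl)ethyl}-4-hydroxybenzoate | COC(=O)c1ccc(O)c(c1)[C@@H](Cc1ccc(O)cc1)c1cc(OCc2ccccc2)cc(OCc2ccccc2)c1
A7 | alternative 3 | methyl (2S,3S)-3-[3,5-bis(benzyloxy)phenyl]-2-(4-hydroxyphenyl)-2,3-dihydro-1-benzofuran-5-carboxylate (trans) | Oc1ccc([C@H]2Oc3ccc(C(=O)OC)cc3[C@@H]2c2cc(OCc4ccccc4)cc(OCc4ccccc4)c2)cc1
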